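**Retrosynthetic overview** (labdane numbering: ring A = C1–C5, C10; ring B = C5–C10; C11–C16 side chain; C17 on C8; C20 on C10)
1. 22 ⇐ diol 21 ⇐ bis-silyl ether 20 ⇐ enal 17. The C7=C8 alkene with its one-carbon substituent on C8 is read as an aldol condensation product (C17 as formyl group, C7 as former aldehyde carbon).
2. Ring B is cut at C9–C10 and C7–C8 together: HAT-initiated Giese addition/aldol annulation of ring-A alkenyl aldehyde 13 with enal 5. Ring A is bought as a cyclohexenone; ring B is formed last, in the key step.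
3. Enabling feature: in ring A the methyl-bearing alkene carbon C10 (a tertiary radical after hydrogen-atom transfer to C1=C10) is 1,4-related to the aldehyde carbon C7 on the C5–C6 arm, so the two-carbon unit C9=C8 of an enal fits between them. The axial methyl on C4 steers the new bond at C10 equatorial, which gives the trans ring fusion.
4. 13 ⇐ 2,4,4-trimethylcyclohex-2-en-1-one 6: CBS reduction, Johnson–Claisen rearrangement (O→C chirality transfer sets C5), allylic oxidation, CBS reduction (C2), silylation, DIBAL-H.
5. 5 ⇐ (S)-citronellol 1 (source of C13): silylation, ozonolysis, Wittig olefination.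

Key step: step 10

Remark: the target is (2R,5R,9R,10R,13S) in this numbering. All bicyclic intermediates have the target's spatial arrangement at C2, C5, C9, C10 and C13: trans fusion, H5 and H9 both anti to the C10 methyl, C2–O equatorial.
Remark: (S)-citronellol and 2,4,4-trimethylcyclohex-2-en-1-one are taken as commercial; C15–O and C2–O are carried as TBS ethers and acetylated at the end.

Step 1
Reactants: 1 (S)-citronellol
Product: 2 tert-butyl{[(3S)-3,7-dimethyloct-6-en-1-yl]oxy}dimethylsilane
Conditions: TBSCl, imidazole, DMF, 25 °C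
Reagents that add atoms: tert-butyldimethylsilyl chloride, CC(C)(C)[Si](C)(C)Cl
Why: Imidazole-assisted silylation of the primary alcohol gives an ether that survives ozone, ylide, hydride and radical conditions and is removed in step 14.

Step 2
Reactants: 2 TBS ether of (S)-citronellol
Product: 4 (4S)-6-[(tert-butyldimethylsilyl)oxy]-4-methylhexanal, via ozonide 3 (not isolated)
Conditions: O3, CH2Cl2/MeOH, −78 °C; then PPh3, −78 → 25 °C
Reagents that add atoms: ozone, [O-][O+]=O
Why: Ozonolysis of the trisubstituted alkene with reductive work-up gives the aldehyde whose carbonyl carbon becomes C9, while the remote C13 stereocentre from the chiral pool is untouched.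

Step 3
Reactants: 4 (4S)-6-[(tert-butyldimethylsilyl)oxy]-4-methylhexanal
Product: 5 (2E,6S)-8-[(tert-butyldimethylsilyl)oxy]-6-methyloct-2-enal
Conditions: Ph3P=CHCHO, toluene, 80 °C
Reagents that add atoms: (triphenylphosphoranylidene)acetaldehyde, O=CC=P(c1ccccc1)(c1ccccc1)c1ccccc1
Why: Wittig olefination with a stabilised ylide gives the E-enal and supplies C8 and C17.

Step 4
Reactants: 6 2,4,4-trimethylcyclohex-2-en-1-one
Product: 7 (1S)-2,4,4-trimethylcyclohex-2-en-1-ol
Conditions: (R)-2-methyl-CBS-oxazaborolidine (10 mol%), BH3·SMe2, THF, −20 °C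
Reagents that add atoms: none
Why: Corey–Bakshi–Shibata reduction in which the α-methylalkenyl arm acts as the large group, so the (R)-catalyst should deliver hydride to give the (S)-allylic alcohol under catalyst control.

Step 5
Reactants: 7 (1S)-2,4,4-trimethylcyclohex-2-en-1-ol
Product: 9 ethyl [(1R)-2,6,6-trimethylcyclohex-2-en-1-yl]acetate, via mixed ketene acetal 8 (not isolated)
Conditions: CH3C(OEt)3, EtCO2H (cat.), 140 °C, removal of EtOH
Reagents that add atoms: triethyl orthoacetate, CC(OCC)(OCC)OCC
Why: Johnson–Claisen rearrangement, in which the suprafacial [3,3] shift of 8 forms the C5–C6 bond next to the gem-dimethyl carbon on the face that carried oxygen, so the carbinol configuration is transferred to C5 and the alkene moves to C1=C10.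

Step 6
Reactants: 9 ethyl [(1R)-2,6,6-trimethylcyclohex-2-en-1-yl]acetate
Product: 10 ethyl [(1R)-2,6,6-trimethyl-4-oxocyclohex-2-en-1-yl]acetate
Conditions: Pd(OH)2/C (cat.), t-BuOOH, K2CO3, CH2Cl2, 4 °C
Reagents that add atoms: tert-butyl hydroperoxide, CC(C)(C)OO
Why: Allylic C–H oxidation by tert-butylperoxyl radicals should take place at the unhindered ring methylene (C2) next to the alkene CH, in preference to the neopentyl tertiary C5–H and the methyl group, and gives the enone without enolising C5.

Step 7
Reactants: 10 ethyl [(1R)-2,6,6-trimethyl-4-oxocyclohex-2-en-1-yl]acetate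
Product: 11 ethyl [(1R,4R)-4-hydroxy-2,6,6-trimethylcyclohex-2-en-1-yl]acetate
Conditions: (S)-2-methyl-CBS-oxazaborolidine (20 mol%), BH3·SMe2, THF, −30 °C
Reagents that add atoms: none
Why: Corey–Bakshi–Shibata reduction of the enone with the alkenyl arm as the large group, so the (S)-catalyst should give the (R)-carbinol at C2, trans to the acetate arm on C5, by catalyst control over the resident centre.

Step 8
Reactants: 11 ethyl [(1R,4R)-4-hydroxy-2,6,6-trimethylcyclohex-2-en-1-yl]acetate
Product: 12 ethyl [(1R,4R)-4-[(tert-butyldimethylsilyl)oxy]-2,6,6-trimethylcyclohex-2-en-1-yl]acetate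
Conditions: TBSCl, imidazole, DMF, 25 °C
Reagents that add atoms: tert-butyldimethylsilyl chloride, CC(C)(C)[Si](C)(C)Cl
Why: Silylation of the secondary allylic alcohol protects C2–O through the hydride and radical steps without touching the stereocentres.

Step 9
Reactants: 12 ethyl [(1R,4R)-4-[(tert-butyldimethylsilyl)oxy]-2,6,6-trimethylcyclohex-2-en-1-yl]acetate
Product: 13 [(1R,4R)-4-[(tert-butyldimethylsilyl)oxy]-2,6,6-trimethylcyclohex-2-en-1-yl]acetaldehyde
Conditions: DIBAL-H, CH2Cl2, −78 °C; Rochelle salt work-up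
Reagents that add atoms: none
Why: Partial ester reduction, in which the tetrahedral aluminium hemiacetal is stable at −78 °C and releases the C7 aldehyde only on work-up.

Step 10
Reactants: 13 [(1R,4R)-4-[(tert-butyldimethylsilyl)oxy]-2,6,6-trimethylcyclohex-2-en-1-yl]acetaldehyde; 5 (2E,6S)-8-[(tert-butyldimethylsilyl)oxy]-6-methyloct-2-enal
Product: 15 trans-fused ring-B β-hydroxy aldehyde (C7–OH, C8–CHO, C9 side chain, C10 methyl; mixture at C7 and C8), via conjugate-adduct enolate 14 (not isolated)
Conditions: Fe(acac)3 (0.5 equiv), PhSiH3, 5 (3 equiv), EtOH/(CH2OH)2, 0 → 25 °C, high concentration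
Reagents that add atoms: none
Why: HAT-initiated Giese addition/aldol annulation (radical–polar crossover): the iron hydride formed from Fe(acac)3 and PhSiH3 transfers a hydrogen atom to C1 of the electron-rich C1=C10 alkene of 13, the tertiary C10 radical adds to the β-carbon (C9) of enal 5, divalent iron reduces the α-formyl radical to enolate 14, and C8 of 14 adds to the C7 aldehyde; the closest known reactions are the iron-mediated reductive coupling of alkenes with enals and enones and its annulative variant in which the enolate is trapped by a carbonyl group tethered to the alkene. Ring B closes by a 6-(enolexo)-exo-trig aldol addition through a chair. C10 is set by ring A: the chair radical is attacked on its equatorial trajectory, syn to H5 and anti to the C6 arm, because the axial trajectory is blocked by the axial methyl on C4, so the former alkene methyl (C20) becomes axial and the ring fusion trans. C9 is set in the Giese step, where the CH2 chain of 5 should take the open sector anti to C5 while the flat C8 terminus lies on the C5 side next to the aldehyde arm, and it is reinforced in the aldol step, in which only this adduct closes through a chair with the chain equatorial while the epimeric adduct is expected to stay as open-chain dialdehyde. C7 and C8 form as mixtures that step 11 erases. The step needs hydrogen-atom transfer to the trisubstituted alkene in preference to the enal (polarity match with the hydridic iron hydride) and intermolecular addition faster than 1,5-hydrogen transfer from the formyl group, both served by an excess of 5 at high concentration.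

Step 11
Reactants: 15 ring-B β-hydroxy aldehyde
Product: 17 bis-silyl enal (C7=C8, C8–CHO), via C7 mesylate 16 (not isolated)
Conditions: MsCl, Et3N, CH2Cl2, 0 → 25 °C
Reagents that add atoms: none
Why: Mesylation and E1cB elimination through the proton at C8, which is α to the formyl group, so all aldol epimers converge on the conjugated C7=C8 enal.

Step 12
Reactants: 17 bis-silyl enal
Product: 18 bis-silyl allylic alcohol (C8–CH2OH, C7=C8)
Conditions: NaBH4, CeCl3·7H2O, MeOH, −40 °C
Reagents that add atoms: none
Why: Luche reduction delivers hydride 1,2 to the enal and leaves the trisubstituted alkene in place.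

Step 13
Reactants: 18 bis-silyl allylic alcohol
Product: 20 bis-silyl ether of the target diol (C8–CH3, C7=C8), via allylic mesylate 19 (not isolated)
Conditions: MsCl, Et3N, CH2Cl2, −30 °C; then LiBHEt3, THF, −30 → 0 °C
Reagents that add atoms: none
Why: Activation of the primary allylic alcohol and direct SN2 displacement by triethylborohydride at the unhindered exocyclic carbon should give the C17 methyl group with the alkene kept at C7=C8.

Step 14
Reactants: 20 bis-silyl ether
Product: 21 diol (C2–OH, C15–OH)
Conditions: TBAF, THF, 25 °C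
Reagents that add atoms: none
Why: Fluoride-driven cleavage of both Si–O bonds, with no stereocentre or alkene involved.

Step 15
Reactants: 21 diol
Product: 22 target diacetate
Conditions: Ac2O, pyridine, DMAP (cat.), CH2Cl2, 25 °C
Reagents that add atoms: acetic anhydride, CC(=O)OC(C)=O
Why: DMAP-catalysed acylation of the primary and the equatorial secondary alcohol with retention at C2.

**Compound list**
1 | (S)-citronellol, (3S)-3,7-dimethyloct-6-en-1-ol | OCC[C@@H](C)CCC=C(C)C | starting material
2 | tert-butyl{[(3S)-3,7-dimethyloct-6-en-1-yl]oxy}dimethylsilane | CC(C)(C)[Si](C)(C)OCC[C@@H](C)CCC=C(C)C | intermediate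
3 | secondary ozonide of 2 (3,3-dimethyl-1,2,4-trioxolane at the former alkene) | CC(C)(C)[Si](C)(C)OCC[C@@H](C)CCC1OOC(C)(C)O1 | intermediate
4 | (4S)-6-[(tert-butyldimethylsilyl)oxy]-4-methylhexanal | CC(C)(C)[Si](C)(C)OCC[C@@H](C)CCC=O | intermediate
5 | (2E,6S)-8-[(tert-butyldimethylsilyl)oxy]-6-methyloct-2-enal | CC(C)(C)[Si](C)(C)OCC[C@@H](C)CC/C=C/C=O | intermediate
6 | 2,4,4-trimethylcyclohex-2-en-1-one | CC1=CC(C)(C)CCC1=O | starting material
7 | (1S)-2,4,4-trimethylcyclohex-2-en-1-ol | O[C@H]1CCC(C)(C)C=C1C | intermediate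
8 | 1-ethoxyethenyl ether of 7 (mixed ketene acetal) | C=C(OCC)O[C@H]1CCC(C)(C)C=C1C | intermediate
9 | ethyl [(1R)-2,6,6-trimethylcyclohex-2-en-1-yl]acetate | CCOC(=O)C[C@@H]1C(C)(C)CCC=C1C | intermediate
10 | ethyl [(1R)-2,6,6-trimethyl-4-oxocyclohex-2-en-1-yl]acetate | CCOC(=O)C[C@@H]1C(C)(C)CC(=O)C=C1C | intermediate
11 | ethyl [(1R,4R)-4-hydroxy-2,6,6-trimethylcyclohex-2-en-1-yl]acetate | CCOC(=O)C[C@@H]1C(C)(C)C[C@@H](O)C=C1C | intermediate
12 | ethyl [(1R,4R)-4-[(tert-butyldimethylsilyl)oxy]-2,6,6-trimethylcyclohex-2-en-1-yl]acetate | CCOC(=O)C[C@@H]1C(C)(C)C[C@@H](O[Si](C)(C)C(C)(C)C)C=C1C | intermediate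
13 | [(1R,4R)-4-[(tert-butyldimethylsilyl)oxy]-2,6,6-trimethylcyclohex-2-en-1-yl]acetaldehyde | O=CC[C@@H]1C(C)(C)C[C@@H](O[Si](C)(C)C(C)(C)C)C=C1C | intermediate
14 | iron enolate of the Giese adduct (C9–C10 formed, C8=C17–O enolate, free C7 aldehyde), drawn as the enolate anion | CC(C)(C)[Si](C)(C)OCC[C@@H](C)CC[C@H](C=C[O-])[C@]1(C)C[C@H](O[Si](C)(C)C(C)(C)C)CC(C)(C)[C@H]1CC=O | intermediate
15 | trans-fused β-hydroxy aldehyde (C7–OH, C8–CHO; target configuration at C2, C5, C9, C10, C13; mixture at C7 and C8) | CC(C)(C)[Si](C)(C)OCC[C@@H](C)CC[C@@H]1C(C=O)C(O)C[C@@H]2C(C)(C)C[C@@H](O[Si](C)(C)C(C)(C)C)C[C@@]12C | intermediate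
16 | C7 methanesulfonate of 15 | CC(C)(C)[Si](C)(C)OCC[C@@H](C)CC[C@@H]1C(C=O)C(OS(C)(=O)=O)C[C@@H]2C(C)(C)C[C@@H](O[Si](C)(C)C(C)(C)C)C[C@@]12C | intermediate
17 | bis-silyl enal (C7=C8, C8–CHO; target configuration at C2, C5, C9, C10, C13) | CC(C)(C)[Si](C)(C)OCC[C@@H](C)CC[C@@H]1C(C=O)=CC[C@@H]2C(C)(C)C[C@@H](O[Si](C)(C)C(C)(C)C)C[C@@]12C | intermediate
18 | bis-silyl allylic alcohol (C8–CH2OH, C7=C8) | CC(C)(C)[Si](C)(C)OCC[C@@H](C)CC[C@@H]1C(CO)=CC[C@@H]2C(C)(C)C[C@@H](O[Si](C)(C)C(C)(C)C)C[C@@]12C | intermediate
19 | allylic methanesulfonate of 18 | CC(C)(C)[Si](C)(C)OCC[C@@H](C)CC[C@@H]1C(COS(C)(=O)=O)=CC[C@@H]2C(C)(C)C[C@@H](O[Si](C)(C)C(C)(C)C)C[C@@]12C | intermediate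
20 | (2R,5R,9R,10R,13S) bis-TBS ether of the target diol (C8–CH3, C7=C8) | CC(C)(C)[Si](C)(C)OCC[C@@H](C)CC[C@@H]1C(C)=CC[C@@H]2C(C)(C)C[C@@H](O[Si](C)(C)C(C)(C)C)C[C@@]12C | intermediate
21 | (2R,5R,9R,10R,13S) diol (C2–OH, C15–OH, C7=C8) | OCC[C@@H](C)CC[C@@H]1C(C)=CC[C@@H]2C(C)(C)C[C@@H](O)C[C@@]12C | intermediate
22 | (2R,5R,9R,10R,13S) diacetate, CNP0220683.1 | CC(=O)OCC[C@@H](C)CC[C@@H]1C(C)=CC[C@@H]2C(C)(C)C[C@@H](OC(C)=O)C[C@@]12C | target

Total step count: 15. Longest linear sequence: 12 steps (6 → 22, steps 4–15).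

**Steps most likely to fail**

Step 10. The likely failure is poor facial discrimination at the β-carbon of the enal, giving a mixture of C9 epimers; 1,5-hydrogen transfer from the formyl group to the C10 radical is a second leak. The fallback replaces kinetic control at C9 by a thermodynamic relay. It sets out from enal 17, whatever its C9 composition. Pinnick oxidation (NaClO2, NaH2PO4, 2-methylbut-2-ene) should give the α,β-unsaturated carboxylic acid F1. Curtius rearrangement (DPPA, Et3N, toluene, 80 °C) and acidic hydrolysis of the vinyl isocyanate should give the C8 ketone F2, with C17 excised. In F2, C9 is α to the carbonyl and is equilibrated (DBU) to the isomer with the side chain equatorial and H9 anti to the C10 methyl. Kinetic deprotonation at the unhindered C7 (LDA, −78 °C) and PhNTf2 give the enol triflate F3. Iron-catalysed cross-coupling with MeMgBr (Fe(acac)3 cat., THF/NMP) comes back to the route at 20.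

Step 7. The likely failure is mismatched double stereodifferentiation, so that hydride is delivered to the wrong face of the isophorone-type enone and the cis-alcohol forms. The fallback sets out from 10. Reduction with NaBH4/CeCl3·7H2O and separation give the cis-alcohol F4. Mitsunobu inversion (4-nitrobenzoic acid, PPh3, DIAD) gives the trans 4-nitrobenzoate F5. Ethanolysis (K2CO3, EtOH) comes back to the route at 11.

Step 13. The likely failure is SN2′ delivery of hydride to C7, which would move the alkene to the exocyclic position, or loss of the primary silyl ether. The fallback uses reductive desulfurisation instead of hydride displacement. It sets out from enal 17. Thioacetalisation (ethane-1,2-dithiol, Zn(OTf)2, CH2Cl2) gives the 1,3-dithiolane F6. Desulfurisation with Raney Ni in acetone comes back to the route at 20, bypassing 18 and 19.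

**Further compounds**
F1 | step 10 | bis-silyl α,β-unsaturated carboxylic acid (C8–CO2H, C7=C8; mixture at C9) | CC(C)(C)[Si](C)(C)OCC[C@@H](C)CCC1C(C(=O)O)=CC[C@@H]2C(C)(C)C[C@@H](O[Si](C)(C)C(C)(C)C)C[C@@]12C
F2 | step 10 | bis-silyl C8 ketone (C17 excised; side chain equatorial at C9, trans-fused) | CC(C)(C)[Si](C)(C)OCC[C@@H](C)CC[C@@H]1C(=O)CC[C@@H]2C(C)(C)C[C@@H](O[Si](C)(C)C(C)(C)C)C[C@@]12C
F3 | step 10 | bis-silyl enol triflate (C7=C8–OTf) | CC(C)(C)[Si](C)(C)OCC[C@@H](C)CC[C@@H]1C(OS(=O)(=O)C(F)(F)F)=CC[C@@H]2C(C)(C)C[C@@H](O[Si](C)(C)C(C)(C)C)C[C@@]12C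
F4 | step 7 | ethyl [(1R,4S)-4-hydroxy-2,6,6-trimethylcyclohex-2-en-1-yl]acetate | CCOC(=O)C[C@@H]1C(C)(C)C[C@H](O)C=C1C
F5 | step 7 | (1R,4R)-4-(2-ethoxy-2-oxoethyl)-3,5,5-trimethylcyclohex-2-en-1-yl 4-nitrobenzoate | CCOC(=O)C[C@@H]1C(C)(C)C[C@@H](OC(=O)c2ccc(cc2)[N+](=O)[O-])C=C1C
F6 | step 13 | bis-silyl 1,3-dithiolane of enal 17 (C8–CH(SCH2CH2S), C7=C8) | CC(C)(C)[Si](C)(C)OCC[C@@H](C)CC[C@@H]1C(C3SCCS3)=CC[C@@H]2C(C)(C)C[C@@H](O[Si](C)(C)C(C)(C)C)C[C@@]12C
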